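## Analysis of the target

The target is a monocyclic tetrahydrofuran lignan. Numbering the ring O1, C2, C3, C4, C5, it carries a 4-hydroxy-3-methoxyphenyl group on C2, a methyl group on C3 and a 4-hydroxy-3,5-dimethoxybenzyl group on C4; C5 is an unsubstituted CH2. The three contiguous stereocentres are (2R,3R,4R). This places aryl and methyl trans and methyl and benzyl trans, the all-trans and thermodynamically preferred arrangement.

The sensitive groups are the two free phenols, which are oxidisable and are therefore masked until the end, and the C2–O1 bond. That bond is a benzylic ether para to an oxygen donor, so it ionises under Lewis or protic acid and can be cut by over-hydrogenolysis.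

Relative configuration is the easier part: C2 and C4 can each be placed trans to C3 by cation capture or by equilibration. The hard part is the absolute configuration at C3, a carbon that bears only H, CH3 and two carbon chains and so offers no handle for a reagent. The strategy reads C2–C3 as the former double bond of an isoeugenol ether, and O1–C5–C4 as the oxygen, carboxyl carbon and α-carbon of a carboxylic acid. The syringylmethyl group on C4 is then simply the substituent of a malonic acid.

## Retrosynthetic reasoning

Target numbering (O1, C2–C5) is used throughout this section. In the lactones 9–11 the systematic locants run the other way: lactone C2 is target C5, C3 is C4, C4 is C3 and C5 is C2.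

**14 from 13.** The two phenolic O–benzyl bonds are cut last. Benzyl ethers keep both rings electron-rich, which the key step needs, survive base, hydride and mild Lewis acid, and leave under neutral hydrogenolysis, which should spare the ring ether if the reaction is stopped in time.

**13 from 11 through 12.** The C5 methylene is traced back to a lactone carbonyl. This adds no carbon and no stereocentre but turns the O1–C5–C4 unit into a carboxylic acid derivative. The forward direction is a two-stage deoxygenation: hydride reduction to lactol 12, then ionic hydrogenation of the C5 oxocarbenium ion.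

**11 from 9 through 10.** A carboxyl group is added to C4, so that C4 becomes a malonate carbon and the corresponding radical becomes easy to generate. Forward, the extra carboxyl is lost on heating to give epimer mixture 10. C4 is then α to the lactone carbonyl and is equilibrated to the trans,trans-lactone 11, so its configuration does not have to be controlled when the bond is made.

**9 from 2 and 8.** This is the key disconnection: the C3–C4 bond and the O1–C2 bond are cut together. Cutting here, rather than at the aryl–C2 bond or the benzylic C–C bond of the side chain, separates the molecule into two pieces of similar size, each a few steps from a commodity phenol, and all 21 carbons of the target are assembled in one step. The forward reaction is a manganese-mediated oxidative annulation. It must generate the malonyl radical of 8, add it to the methyl-bearing carbon of alkene 2, oxidise the benzylic radical to the cation and close the lactone anti to the methyl group. The face of the alkene that is attacked fixes C3 and, through it, C2; this is the one element for which no established control exists, and the route places its risk there.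

**8 from 4 and 5 through 6 and 7; 4 from 3.** The benzylic C–C bond of the malonic acid is cut as a condensation of aldehyde 4 with malonate 5, followed by conjugate reduction and hydrolysis. This avoids an ionisation-prone 4-alkoxy-3,5-dimethoxybenzyl halide and any double alkylation. Aldehyde 4 is the O-benzyl ether of 3.

**2 from 1.** The alkene partner is the O-benzyl ether of 1. Its double-bond geometry is not critical, because the radical and cation intermediates of the key step lose that information.

## Alternatives that were turned down

**Alternative 1: oxocarbenium–alkene cyclisation with ring-contracting pinacol shift.**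
- Disconnection: the C2–C3 and C4–C5 bonds, with the C4 side chain reduced to a formyl group.
- Forward key step: SnCl4 opens an aryl acetal made from a protected vanillin and a chiral-pool alkenyl diol. The oxocarbenium ion adds to the propenyl group, and a pinacol shift contracts the six-membered cation to the tetrahydrofuran aldehyde A1.
- For: the absolute configuration comes from the chiral pool by chirality transfer through a chair transition state. An (E)-oxocarbenium ion and an (E)-alkene should give C2/C3 trans, and the formyl-bearing C4 can be equilibrated.
- Against: A1 lacks the whole syringyl ring. It must be added as an aryl metal to the aldehyde, and the resulting benzylic alcohol must be deoxygenated next to an acid-labile 2-aryl ether. The cation formed in the cyclisation is only secondary. The oxocarbenium ion of an electron-rich benzaldehyde is stabilised and sluggish.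
- Comparison: this route is stronger on absolute stereocontrol, which rests on a known transfer rather than on an unproven catalyst. The chosen route offers convergence instead: both aryl groups and every carbon are in place after one step, and the post-annulation sequence is four steps rather than about seven.

**Alternative 2: donor–acceptor cyclopropane plus a one-carbon aldehyde.**
- Disconnection: the O1–C2 and C4–C5 bonds.
- Forward key step: Sn(OTf)2 activates the enantioenriched trans-cyclopropane diester A2. The aldehyde oxygen attacks the aryl-bearing carbon with inversion, and the malonate carbon closes onto the carbonyl carbon to give A3.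
- For: the annulation is catalytic and stereospecific, so the configuration of the cyclopropane is carried into the ring.
- Against: inversion at the benzylic carbon turns the trans-cyclopropane into the C2/C3-cis ring, so C2 has to be epimerised later by acid. The geminal diester on C4 must be cut down to one carbon and then joined to the syringyl ring through an sp3–sp2 bond, which costs at least five steps. The phenol has to be carried as a tosylate to keep the donor ring from racemising the cyclopropane, and then re-protected or freed. A2 itself needs an asymmetric cyclopropanation of an internal styrene.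
- Comparison: this route is as strong or stronger in that its stereospecificity is established chemistry. The chosen route is much shorter, brings the benzyl group in with the malonate, and gives C2/C3 trans directly.

**Alternative 3: chiral-pool cyclopropane lactone opened by an arylcopper reagent.**
- Disconnection: the bond between the side-chain CH2 and the syringyl ring, and the C3–CH3 bond.
- Forward key step: an arylcopper reagent (ArMgBr with CuI) opens the bicyclic lactone A4 at its cyclopropane CH2. The released lactone–malonate enolate is methylated in the same flask to give A5.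
- For: C4 is fixed from an inexpensive enantiopure three-carbon epoxide, and both the formation of A4 and its homoconjugate opening are reliable. No resolution and no unknown catalysis is needed. On absolute configuration this is the most secure of the four routes.
- Against: A5 still lacks the guaiacyl ring and the C2 stereocentre. After decarboxylation, the aryl group must be added to the lactone carbonyl and the resulting 2-aryl oxocarbenium ion reduced. Hydride delivery anti to the C3 methyl group would give C2/C3 cis, so the required trans relationship would rest on a later acid equilibration. The sequence is linear.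
- Comparison: stronger on absolute control. The chosen route is shorter and convergent, and it sets C2 trans to C3 in the bond-forming event itself.

Key step: step 6

Assumption: the sense of induction of the chiral ligand in step 6 cannot be derived with confidence. The ligand is defined as the antipode that gives (3R,4R,5R)-9; the first experiment shows which one that is.

## Route

Step 1
Reactants: 1 isoeugenol
Product: 2 (E)-1-(benzyloxy)-2-methoxy-4-(prop-1-en-1-yl)benzene
Conditions: BnBr, K2CO3, acetone, reflux; recrystallisation from EtOH
Reagents that add atoms: benzyl bromide, BrCc1ccccc1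
Why: Williamson etherification of the phenoxide; the alkene is untouched, and any (Z)-isomer from commercial isoeugenol is removed by crystallisation, although both isomers would converge in step 6.

Step 2
Reactants: 3 syringaldehyde
Product: 4 4-(benzyloxy)-3,5-dimethoxybenzaldehyde
Conditions: BnBr, K2CO3, DMF, 60 °C
Reagents that add atoms: benzyl bromide, BrCc1ccccc1
Why: Williamson etherification; the flanked but acidic phenol is alkylated cleanly in a dipolar solvent and the aldehyde is inert.

Step 3
Reactants: 4 4-(benzyloxy)-3,5-dimethoxybenzaldehyde; 5 dimethyl malonate
Product: 6 dimethyl 2-[4-(benzyloxy)-3,5-dimethoxybenzylidene]malonate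
Conditions: piperidine (cat.), AcOH (cat.), toluene, reflux, Dean–Stark trap
Reagents that add atoms: none
Why: Knoevenagel condensation driven by azeotropic removal of water; it forms the benzylic C–C bond without an ionisation-prone benzyl halide and cannot over-alkylate.

Step 4
Reactants: 6 dimethyl 2-[4-(benzyloxy)-3,5-dimethoxybenzylidene]malonate
Product: 7 dimethyl 2-[4-(benzyloxy)-3,5-dimethoxybenzyl]malonate
Conditions: NaBH4, MeOH–THF, 0 °C
Reagents that add atoms: none
Why: conjugate hydride reduction of an alkylidene malonate; the doubly activated alkene is reduced far faster than the esters, and no stereocentre is formed.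

Step 5
Reactants: 7 dimethyl 2-[4-(benzyloxy)-3,5-dimethoxybenzyl]malonate
Product: 8 2-[4-(benzyloxy)-3,5-dimethoxybenzyl]malonic acid
Conditions: KOH, MeOH–H2O, 50 °C; then aq. HCl, 0 °C, extraction and drying below 40 °C
Reagents that add atoms: potassium hydroxide (hydroxide oxygen of each carboxyl group), [K+].[OH-]
Why: ester saponification; the aryl benzyl ether is inert to base, and the free malonic acid does not decarboxylate at the temperatures used.

Step 6
Reactants: 2 (E)-1-(benzyloxy)-2-methoxy-4-(prop-1-en-1-yl)benzene; 8 2-[4-(benzyloxy)-3,5-dimethoxybenzyl]malonic acid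
Product: 9 (3R,4R,5R)-5-[4-(benzyloxy)-3-methoxyphenyl]-3-[4-(benzyloxy)-3,5-dimethoxybenzyl]-4-methyl-2-oxotetrahydrofuran-3-carboxylic acid
Conditions: 8 (1.3 equiv), Mn(OTf)2 (10 mol %), the appropriate enantiomer of PDP [1,1'-bis(pyridin-2-ylmethyl)-2,2'-bipyrrolidine] (11 mol %), NaOAc, n-Bu4NBF4, MeCN–AcOH 9:1, graphite felt anode, Pt cathode, divided cell, anode held at the manganese wave, 2.2 F/mol, 30 °C
Reagents that add atoms: none
Why: Proposed new method: the anode oxidises the ligated divalent manganese to the trivalent complex, which takes up 8 as a six-membered dicarboxylate chelate on its two cis sites and oxidises it by inner-sphere electron transfer, with loss of the α-proton, to the tertiary malonyl radical; this electrophilic radical adds to the methyl-bearing carbon of the electron-rich styrene 2, the only regiochemistry that leaves an aryl-stabilised benzylic radical, and so forms the C3–C4 bond (target numbering). A second one-electron oxidation, by trivalent manganese or at the anode, gives the 4-benzyloxy-3-methoxybenzyl cation, and a carboxyl oxygen captures it in a 5-exo-trig closure that forms the O1–C2 bond and the lactone ring. The closest known reaction type is the racemic Mn(OAc)3-mediated lactone annulation of styrenes with malonic acids, which also runs with anodic regeneration of the oxidant; the chiral ligand, and with it the enantioselective course, is what is new. C3 is the centre the ligand has to control: as long as the radical stays chelated to divalent manganese, the twofold axis of the complex passes through the radical carbon, its two faces are equivalent, and the pyridine walls of the ligand only have to tell the two faces of the alkene apart, much as complexes of this family differentiate positions a few atoms away from a bound carboxylate in oxidative lactonisations. C2 follows from C3 by substrate control, because the carboxyl group closes on the cation anti to the neighbouring methyl group and the trans lactone is also the more stable one. The malonate carbon (C4 of the target) forms as whichever epimer the closing carboxyl group dictates, drawn here with benzyl trans to methyl, and is reset in step 7. The step also needs oxidation of the malonic acid in preference to the two electron-rich arenes and the alkene, which the low working potential of the mediator and the ready enolisation of the chelated acid are meant to secure, and it stops after one annulation because the malonate carbon of 9 is quaternary.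

Step 7
Reactants: 9 (3R,4R,5R)-5-[4-(benzyloxy)-3-methoxyphenyl]-3-[4-(benzyloxy)-3,5-dimethoxybenzyl]-4-methyl-2-oxotetrahydrofuran-3-carboxylic acid
Product: 11 (3R,4R,5R)-5-[4-(benzyloxy)-3-methoxyphenyl]-3-[4-(benzyloxy)-3,5-dimethoxybenzyl]-4-methyldihydrofuran-2(3H)-one, via the C3-epimeric decarboxylated lactone 10 (not isolated)
Conditions: pyridine, reflux; then DBU (0.3 equiv), toluene, 80 °C
Reagents that add atoms: none
Why: thermal decarboxylation of a malonic acid half-ester type acid through its enol, then base-mediated equilibration of the centre α to the lactone carbonyl; the benzyl group settles trans to the adjacent methyl group, the more stable arrangement, and the other two centres are not enolisable.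

Step 8
Reactants: 11 (3R,4R,5R)-5-[4-(benzyloxy)-3-methoxyphenyl]-3-[4-(benzyloxy)-3,5-dimethoxybenzyl]-4-methyldihydrofuran-2(3H)-one
Product: 12 (3R,4R,5R)-5-[4-(benzyloxy)-3-methoxyphenyl]-3-[4-(benzyloxy)-3,5-dimethoxybenzyl]-4-methyltetrahydrofuran-2-ol (both anomers)
Conditions: i-Bu2AlH (DIBAL-H, 1.1 equiv), CH2Cl2, −78 °C; aq. KNa tartrate
Reagents that add atoms: none
Why: partial reduction of a lactone to the lactol; the tetrahedral aluminium hemiacetal is stable at low temperature until work-up, the α-centre is not epimerised under these non-basic conditions, and the new anomeric centre is removed in step 9.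

Step 9
Reactants: 12 (3R,4R,5R)-5-[4-(benzyloxy)-3-methoxyphenyl]-3-[4-(benzyloxy)-3,5-dimethoxybenzyl]-4-methyltetrahydrofuran-2-ol
Product: 13 (2R,3R,4R)-2-[4-(benzyloxy)-3-methoxyphenyl]-4-[4-(benzyloxy)-3,5-dimethoxybenzyl]-3-methyltetrahydrofuran
Conditions: Et3SiH (3 equiv), BF3·OEt2 (1.5 equiv), CH2Cl2, −78 to −40 °C
Reagents that add atoms: none
Why: ionic hydrogenation; BF3 ionises the lactol to the C5 oxocarbenium ion (target numbering), which the silane reduces, so no stereocentre is formed or touched, and the low temperature is meant to keep the benzylic C2–O1 bond from ionising.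

Step 10
Reactants: 13 (2R,3R,4R)-2-[4-(benzyloxy)-3-methoxyphenyl]-4-[4-(benzyloxy)-3,5-dimethoxybenzyl]-3-methyltetrahydrofuran
Product: 14 4-{[(3R,4R,5R)-5-(4-hydroxy-3-methoxyphenyl)-4-methyltetrahydrofuran-3-yl]methyl}-2,6-dimethoxyphenol
Conditions: H2 (1 atm), 10% Pd/C, EtOAc–EtOH, rt, stopped at full conversion
Reagents that add atoms: none
Why: hydrogenolysis of aryl benzyl ethers under neutral conditions, which is much faster than cleavage of the dialkyl-type benzylic ring ether; no stereocentre is involved.

## Compound list

1 | isoeugenol, (E)-2-methoxy-4-(prop-1-en-1-yl)phenol | C/C=C/c1ccc(O)c(OC)c1 | starting material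
2 | (E)-1-(benzyloxy)-2-methoxy-4-(prop-1-en-1-yl)benzene | C/C=C/c1ccc(OCc2ccccc2)c(OC)c1 | intermediate
3 | syringaldehyde, 4-hydroxy-3,5-dimethoxybenzaldehyde | COc1cc(C=O)cc(OC)c1O | starting material
4 | 4-(benzyloxy)-3,5-dimethoxybenzaldehyde | COc1cc(C=O)cc(OC)c1OCc1ccccc1 | intermediate
5 | dimethyl malonate | COC(=O)CC(=O)OC | starting material
6 | dimethyl 2-[4-(benzyloxy)-3,5-dimethoxybenzylidene]malonate | COC(=O)C(=Cc1cc(OC)c(OCc2ccccc2)c(OC)c1)C(=O)OC | intermediate
7 | dimethyl 2-[4-(benzyloxy)-3,5-dimethoxybenzyl]malonate | COC(=O)C(Cc1cc(OC)c(OCc2ccccc2)c(OC)c1)C(=O)OC | intermediate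
8 | 2-[4-(benzyloxy)-3,5-dimethoxybenzyl]malonic acid | OC(=O)C(Cc1cc(OC)c(OCc2ccccc2)c(OC)c1)C(=O)O | intermediate
9 | (3R,4R,5R)-5-[4-(benzyloxy)-3-methoxyphenyl]-3-[4-(benzyloxy)-3,5-dimethoxybenzyl]-4-methyl-2-oxotetrahydrofuran-3-carboxylic acid (C3 drawn with benzyl trans to methyl; the C3 epimer is equally usable) | COc1cc([C@@H]2OC(=O)[C@@](Cc3cc(OC)c(OCc4ccccc4)c(OC)c3)(C(=O)O)[C@H]2C)ccc1OCc1ccccc1 | intermediate
10 | (4R,5R)-5-[4-(benzyloxy)-3-methoxyphenyl]-3-[4-(benzyloxy)-3,5-dimethoxybenzyl]-4-methyldihydrofuran-2(3H)-one, mixture of C3 epimers | COc1cc([C@@H]2OC(=O)C(Cc3cc(OC)c(OCc4ccccc4)c(OC)c3)[C@H]2C)ccc1OCc1ccccc1 | intermediate (not isolated)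
11 | (3R,4R,5R)-5-[4-(benzyloxy)-3-methoxyphenyl]-3-[4-(benzyloxy)-3,5-dimethoxybenzyl]-4-methyldihydrofuran-2(3H)-one | COc1cc([C@@H]2OC(=O)[C@H](Cc3cc(OC)c(OCc4ccccc4)c(OC)c3)[C@H]2C)ccc1OCc1ccccc1 | intermediate
12 | (3R,4R,5R)-5-[4-(benzyloxy)-3-methoxyphenyl]-3-[4-(benzyloxy)-3,5-dimethoxybenzyl]-4-methyltetrahydrofuran-2-ol, both anomers | COc1cc([C@@H]2OC(O)[C@H](Cc3cc(OC)c(OCc4ccccc4)c(OC)c3)[C@H]2C)ccc1OCc1ccccc1 | intermediate
13 | (2R,3R,4R)-2-[4-(benzyloxy)-3-methoxyphenyl]-4-[4-(benzyloxy)-3,5-dimethoxybenzyl]-3-methyltetrahydrofuran | COc1cc([C@@H]2OC[C@H](Cc3cc(OC)c(OCc4ccccc4)c(OC)c3)[C@H]2C)ccc1OCc1ccccc1 | intermediate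
14 | 4-{[(3R,4R,5R)-5-(4-hydroxy-3-methoxyphenyl)-4-methyltetrahydrofuran-3-yl]methyl}-2,6-dimethoxyphenol | COc1cc([C@@H]2OC[C@H](Cc3cc(OC)c(O)c(OC)c3)[C@H]2C)ccc1O | target

## Step count and least certain steps

Total: 10 steps. Longest linear sequence: 9 steps (3 to 14, steps 2 to 10). Step 1 is the only step of the shorter branch.

**Step 6 (key step, proposed new method).**
- What is most likely to go wrong: the malonyl radical leaves the manganese coordination sphere before it adds to the alkene. The addition then proceeds without facial bias and the lactone acid is formed with the right constitution and trans relationship but in racemic form. A second failure mode is direct anodic oxidation of the electron-rich alkene when the potential drifts above the mediator wave.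
- Fallback (known chemistry): 2 and 8 are combined in the ligand-free annulation with Mn(OAc)3·2H2O (2.2 equiv) in AcOH at 60 °C, which gives the racemic lactone acid F1. Decarboxylation and DBU equilibration as in step 7 give the racemic trans,trans-lactone F2. AlMe3-mediated aminolysis with (S)-1-phenylethylamine in CH2Cl2 turns F2 into two diastereomeric γ-hydroxy amides, the (2R,3R,4R) amide F3 and the (2S,3S,4S) amide F4, which are separated by crystallisation or chromatography. Heating F3 with aqueous H2SO4 in dioxane closes the lactone again and returns the route to 11.

**Step 9.**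
- What is most likely to go wrong: the Lewis acid ionises the benzylic C2–O1 bond next to the electron-rich ring, and the silane then reduces the benzylic cation, opening the ring. Epimerisation at C2 by the same ionisation is less of a concern, because the all-trans isomer is the stable one.
- Fallback: 11 is reduced with LiAlH4 in THF to the diol F5. The primary alcohol is sulfonylated selectively (TsCl, Et3N, cat. DMAP, CH2Cl2, 0 °C) to the tosylate F6. NaH in THF then closes the ring by Williamson displacement at the primary carbon, with the benzylic oxygen as nucleophile and therefore with retention at C2, and the route is rejoined at 13.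

**Step 10.**
- What is most likely to go wrong: over-reduction, in which the benzylic ring C–O bond is hydrogenolysed after the benzyl ethers have gone.
- Fallback: 13 is debenzylated without hydrogen by BCl3 in CH2Cl2 at −78 °C with pentamethylbenzene as benzyl-cation scavenger, which leads directly to 14. This fallback forms no new intermediate.

**Step 7.**
- What is most likely to go wrong: the base equilibration stops at a mixture that still holds a substantial share of the epimer with benzyl cis to methyl.
- Fallback: the epimer mixture 10 is carried on without equilibration. Reduction with i-Bu2AlH as in step 8 gives the lactol epimer mixture F7. Its masked aldehyde is equilibrated at the α-carbon with K2CO3 in MeOH through the open-chain γ-hydroxy aldehyde, which cannot undergo a retro-aldol reaction. The all-trans lactol 12 is obtained and the route is rejoined there.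

## Further compounds

F1 | step 6 | racemic trans-5-[4-(benzyloxy)-3-methoxyphenyl]-3-[4-(benzyloxy)-3,5-dimethoxybenzyl]-4-methyl-2-oxotetrahydrofuran-3-carboxylic acid, C3 epimers (both enantiomers written) | COc1cc([C@@H]2OC(=O)C(Cc3cc(OC)c(OCc4ccccc4)c(OC)c3)(C(=O)O)[C@H]2C)ccc1OCc1ccccc1.COc1cc([C@H]2OC(=O)C(Cc3cc(OC)c(OCc4ccccc4)c(OC)c3)(C(=O)O)[C@@H]2C)ccc1OCc1ccccc1
F2 | step 6 | racemic (3R*,4R*,5R*)-5-[4-(benzyloxy)-3-methoxyphenyl]-3-[4-(benzyloxy)-3,5-dimethoxybenzyl]-4-methyldihydrofuran-2(3H)-one (both enantiomers written) | COc1cc([C@@H]2OC(=O)[C@H](Cc3cc(OC)c(OCc4ccccc4)c(OC)c3)[C@H]2C)ccc1OCc1ccccc1.COc1cc([C@H]2OC(=O)[C@@H](Cc3cc(OC)c(OCc4ccccc4)c(OC)c3)[C@@H]2C)ccc1OCc1ccccc1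
F3 | step 6 | (2R,3R,4R)-4-[4-(benzyloxy)-3-methoxyphenyl]-2-[4-(benzyloxy)-3,5-dimethoxybenzyl]-4-hydroxy-3-methyl-N-[(1S)-1-phenylethyl]butanamide | COc1cc([C@H](O)[C@H](C)[C@@H](Cc2cc(OC)c(OCc3ccccc3)c(OC)c2)C(=O)N[C@@H](C)c2ccccc2)ccc1OCc1ccccc1
F4 | step 6 | (2S,3S,4S)-4-[4-(benzyloxy)-3-methoxyphenyl]-2-[4-(benzyloxy)-3,5-dimethoxybenzyl]-4-hydroxy-3-methyl-N-[(1S)-1-phenylethyl]butanamide | COc1cc([C@@H](O)[C@@H](C)[C@H](Cc2cc(OC)c(OCc3ccccc3)c(OC)c2)C(=O)N[C@@H](C)c2ccccc2)ccc1OCc1ccccc1
F5 | step 9 | (1R,2R,3R)-1-[4-(benzyloxy)-3-methoxyphenyl]-3-[4-(benzyloxy)-3,5-dimethoxybenzyl]-2-methylbutane-1,4-diol | COc1cc([C@H](O)[C@H](C)[C@@H](Cc2cc(OC)c(OCc3ccccc3)c(OC)c2)CO)ccc1OCc1ccccc1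
F6 | step 9 | (2R,3R,4R)-4-[4-(benzyloxy)-3-methoxyphenyl]-2-[4-(benzyloxy)-3,5-dimethoxybenzyl]-4-hydroxy-3-methylbutyl 4-methylbenzenesulfonate | COc1cc([C@H](O)[C@H](C)[C@@H](Cc2cc(OC)c(OCc3ccccc3)c(OC)c2)COS(=O)(=O)c2ccc(C)cc2)ccc1OCc1ccccc1
F0 | step 10 | none | none
F7 | step 7 | (4R,5R)-5-[4-(benzyloxy)-3-methoxyphenyl]-3-[4-(benzyloxy)-3,5-dimethoxybenzyl]-4-methyltetrahydrofuran-2-ol, mixture of C3 epimers and anomers | COc1cc([C@@H]2OC(O)C(Cc3cc(OC)c(OCc4ccccc4)c(OC)c3)[C@H]2C)ccc1OCc1ccccc1
A1 | alternative 1 | (3R,4R,5R)-5-[4-(benzyloxy)-3-methoxyphenyl]-4-methyltetrahydrofuran-3-carbaldehyde | COc1cc([C@@H]2OC[C@H](C=O)[C@H]2C)ccc1OCc1ccccc1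
A2 | alternative 2 | dimethyl (2R,3S)-2-[3-methoxy-4-(tosyloxy)phenyl]-3-methylcyclopropane-1,1-dicarboxylate | COc1cc([C@H]2[C@H](C)C2(C(=O)OC)C(=O)OC)ccc1OS(=O)(=O)c1ccc(C)cc1
A3 | alternative 2 | dimethyl (4R,5S)-5-[3-methoxy-4-(tosyloxy)phenyl]-4-methyldihydrofuran-3,3(2H)-dicarboxylate | COc1cc([C@H]2OCC(C(=O)OC)(C(=O)OC)[C@H]2C)ccc1OS(=O)(=O)c1ccc(C)cc1
A4 | alternative 3 | methyl (1S,5R)-2-oxo-3-oxabicyclo[3.1.0]hexane-1-carboxylate | O=C1OC[C@@H]2C[C@]12C(=O)OC
A5 | alternative 3 | methyl (3R,4R)-4-[4-(benzyloxy)-3,5-dimethoxybenzyl]-3-methyl-2-oxotetrahydrofuran-3-carboxylate | O=C1OC[C@H](Cc2cc(OC)c(OCc3ccccc3)c(OC)c2)[C@]1(C)C(=O)OC
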